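**Retrosynthetic overview**
1. δ-Tocopherol (7) comes from cleaving the C2–O bond: a diastereotopic-face-selective, Markovnikov intramolecular hydroalkoxylation of the planar trisubstituted alkene in an ortho-phytylphenol. This step forms the only new ring (the pyran ring) and sets the C2 quaternary stereocenter.
2. The ortho-phytylphenol comes from Friedel–Crafts ortho-allylation of 4-hydroxy-3-methylphenyl pivalate with natural (7R,11R)-phytol. Phytol supplies C4–C13′, the 12′-methyl and both side-chain stereocenters (4′R, 8′R).
3. The pivalate arene comes from toluhydroquinone (cheap aromatic feedstock) by sterically selective mono-pivaloylation. The pivalate blocks the para oxygen, directs alkylation to the free phenol's open ortho position, and keeps the ring electron-poor enough to avoid oxidation.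

Assumptions: commercial phytol is (2E,7R,11R), which corresponds to 4′R,8′R in the product. The chiral acid antipode that gives 2R is found by screening both enantiomers.

---

**Step 1**
Reactants: 1 (2-methylbenzene-1,4-diol, toluhydroquinone) and 2 (pivaloyl chloride)
Product: 3 (4-hydroxy-3-methylphenyl pivalate)
Conditions: PivCl (0.95 equiv), pyridine, CH2Cl2, 0 °C → rt
Reagents that add atoms: pivaloyl chloride, CC(C)(C)C(=O)Cl (adds the pivaloyl group)
Why: The bulky acyl chloride acylates the unhindered OH (meta to Me) in preference to the OH flanked by the ortho methyl, so the hindered OH stays free for later ring closure (esterification, sterically controlled).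

**Step 2**
Reactants: 3 and 4 ((2E,7R,11R)-phytol)
Product: 5 (4-hydroxy-3-methyl-5-[(2E,7R,11R)-3,7,11,15-tetramethylhexadec-2-en-1-yl]phenyl pivalate)
Conditions: 3 (2 equiv), 4 (1 equiv), BF3·OEt2 (10 mol%), CH2Cl2, 0 °C → rt, 2 h
Reagents that add atoms: none (BF3 is a catalyst; the product is the condensation product minus water)
Why: Friedel–Crafts allylation. The phytyl cation is attacked at its primary terminus. The only position ortho or para to the free OH that is open is C6 of the arene, and the electron-withdrawing OPiv deactivates the positions next to it, so C-alkylation gives only 5 with the E-trisubstituted alkene retained. Mild temperature and a short reaction time avoid the usual non-stereoselective acid cyclization to the chroman. No stereocenter is made here, and the 7R and 11R centers are untouched.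

**Step 3 (key step)**
Reactants: 5
Product: 6 ((2R,4′R,8′R)-δ-tocopheryl pivalate)
Conditions: chiral confined imidodiphosphorimidate (IDPi) Brønsted acid (5 mol%, antipode giving 2R), cyclohexane or toluene, 0.05 M, 4 Å MS, 40 °C, 48–72 h
Reagents that add atoms: none (isomerization)
Why: Proposed new method: the strongly acidic chiral IDPi protonates C3 of the trisubstituted alkene in a concerted, counter-anion-assisted Markovnikov addition. The phenol OH attacks the developing tertiary center C2 (6-endo) inside the confined chiral pocket, so the catalyst, not the remote 4′/8′ centers, selects the alkene face and sets C2 as R. The closest known reaction type is chiral-acid-catalyzed intramolecular hydroalkoxylation of unactivated alkenols, and the racemic version of this cyclization is the industrial acid-catalyzed tocopherol ring closure. The main risk is discriminating CH3 from CH2R at C2. Any minor 2S diastereomer is separable by chiral HPLC.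

**Step 4**
Reactants: 6
Product: 7 (δ-tocopherol, (2R,4′R,8′R))
Conditions: LiAlH4, THF, 0 °C → 60 °C, under Ar; then aqueous HCl workup
Reagents that add atoms: none (hydride and workup only supply H; neopentyl alcohol is the by-product)
Why: Reductive cleavage of the pivalate ester frees the 6-OH. The tertiary aryl alkyl ether of the chroman and the alkyl side chain are inert, and no stereocenter is epimerizable under these basic conditions.

---

**Compound list**

| # | Name | SMILES | Role |
|---|---|---|---|
| 1 | 2-Methylbenzene-1,4-diol (toluhydroquinone) | Cc1cc(O)ccc1O | starting material |
| 2 | Pivaloyl chloride | CC(C)(C)C(=O)Cl | starting material (reagent) |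
| 3 | 4-Hydroxy-3-methylphenyl pivalate | CC(C)(C)C(=O)Oc1ccc(O)c(C)c1 | intermediate |
| 4 | (2E,7R,11R)-Phytol | OC/C=C(\C)CCC[C@H](C)CCC[C@H](C)CCCC(C)C | starting material |
| 5 | 4-Hydroxy-3-methyl-5-[(2E,7R,11R)-phytyl]phenyl pivalate | CC(C)(C)C(=O)Oc1cc(C)c(O)c(C/C=C(\C)CCC[C@H](C)CCC[C@H](C)CCCC(C)C)c1 | intermediate |
| 6 | (2R,4′R,8′R)-δ-Tocopheryl pivalate | CC(C)(C)C(=O)Oc1cc(C)c2O[C@](C)(CCC[C@H](C)CCC[C@H](C)CCCC(C)C)CCc2c1 | intermediate |
| 7 | δ-Tocopherol | Cc1cc(O)cc2c1O[C@](C)(CCC[C@H](C)CCC[C@H](C)CCCC(C)C)CC2 | target |

Checks done:
- Formulas: 5 is C32H54O3, 6 is its isomer, and 7 is C27H46O2.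
- Stereochemistry: the SMILES of 6 and 7 share the same neighbor order at C2, giving 2R. C4′ and C8′ are R, matching 7R,11R of phytol.
- Ring: the 8-methyl sits ortho to the ring oxygen, and the 6-oxygen is para to it.

**Total steps:** 4. **Longest linear sequence:** 4 (toluhydroquinone → 3 → 5 → 6 → 7).

**Three steps most likely to fail**
1. **Step 3 (diastereoselective cyclization).** Discriminating CH3 from CH2R at C2 may give low de, and acid could reopen the tertiary ether and erode C2. Fallback: cyclize non-selectively with ZnCl2/HCl, then separate the 2R,4′R,8′R and 2S,4′R,8′R diastereomers by preparative chiral-phase HPLC or SFC.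
2. **Step 2 (regioselective allylation without premature cyclization).** Alkylation ortho to the OPiv group, SN2′ attack, or non-stereoselective chroman formation could compete. Fallback: ortho-brominate 3 (NBS), then couple the aryl Grignard or boronate with (E)-phytyl bromide (Cu or Pd catalysis). This regiospecific aryl–allyl coupling replaces the electrophilic substitution.
3. **Step 1 (monoesterification selectivity).** Mixtures of mono- and diester, or the wrong regioisomer, may form. Fallback: make the regiodefined 4-acetoxy-2-methylphenol by Fries rearrangement of o-cresyl acetate to 4-hydroxy-3-methylacetophenone, then Baeyer–Villiger oxidation, and carry the acetate through the same steps (final removal with K2CO3/MeOH or LiAlH4).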